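A direct plan would grow the pyrrole ring on 2,5-dibromoaniline A1 by a Gassman oxindole synthesis with ethyl 2-(methylsulfanyl)acetate A2 to give racemic 4,7-dibromo-3-(methylsulfanyl)indolin-2-one A3. It would then remove the sulfur to reach 4,7-dibromoindolin-2-one A4 and chlorodehydrate the lactam to 4,7-dibromo-2-chloro-1H-indole A5 before brominating C3 last.
Its weakest steps would be:
- The Gassman ring construction: four events in one pot (N-chlorination, azasulfonium formation, ylide [2,3]-shift, lactamisation) on a doubly deactivated aniline, with the new C–C bond forced onto the one free ortho carbon, which sits next to a bromine.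
- The reductive desulfurisation: a whole step that builds nothing, because sulfur and a stereocentre are installed only to be erased, and it exposes aryl bromides to a dissolving metal.
- The chlorodehydration of the oxindole: it must deliver a 3-unsubstituted 2-chloroindole, an acid-labile enamine-like compound, under hot acidic conditions that favour self-condensation, and that product must then survive one more halogenation.

**Retrosynthetic overview**
The vicinal pair C2–Cl / C3–Br on the pyrrole ring (N1, C2, C3, C3a, C7a) is traced back to a geminal CBrCl vinyl terminus. An aryl nitrenoid closes N1–C2 onto ArCH=CBrCl, and a 1,2-shift of bromine from C2 to C3 then gives the fully halogenated N–H indole in one operation.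
The azidostyrene comes from 3,6-dibromo-2-fluorobenzaldehyde in two steps: azide SNAr at the formyl-activated fluoride, then a phosphine-free Wittig bromochloromethylenation.
Ring order: the benzene ring (C3a–C7a) is bought with both bromines in place, and the pyrrole ring closes last at N1–C2 (not at C3–C3a, and not by lactamisation).
The design has no sulfur detour, no oxindole, no chlorodehydration, no 3-unsubstituted 2-chloroindole and no late electrophilic halogenation.

Key step: step 3

Assumption: compound 1, 3,6-dibromo-2-fluorobenzaldehyde, is taken as a catalogue building block.

**Step 1**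
Reactants: 1 3,6-dibromo-2-fluorobenzaldehyde
Product: 2 2-azido-3,6-dibromobenzaldehyde
Conditions: NaN3 (1.3 equiv), DMSO, 40 °C, dark
Reagents that add atoms: sodium azide, [Na+].[N-]=[N+]=[N-]
Why: Nucleophilic aromatic substitution by addition–elimination at the fluoride ortho to the formyl group; fluoride is displaced far faster than bromide in this mechanism, so the formyl-activated C6 bromide and the unactivated C3 bromide should stay, and the mild temperature should keep the azide from losing nitrogen onto the neighbouring formyl group.

**Step 2**
Reactants: 2 2-azido-3,6-dibromobenzaldehyde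
Product: 3 2-azido-1,4-dibromo-3-(2-bromo-2-chloroethenyl)benzene (E/Z mixture)
Conditions: [Ph3PCH2Cl]Cl (1.5 equiv), NaN(SiMe3)2 (1.5 equiv), THF, −78 °C; Br2 (1.45 equiv), −78 °C; NaN(SiMe3)2 (1.45 equiv), −78 °C; then 2, −78 °C → rt
Reagents that add atoms: (chloromethyl)triphenylphosphonium chloride, [Cl-].ClC[P+](c1ccccc1)(c1ccccc1)c1ccccc1; bromine, BrBr
Why: Wittig dihalomethylenation of a non-enolisable aldehyde with a bromochloromethylene ylide made by α-bromination and re-deprotonation of the chloromethylene ylide (a known way to α-halo ylides), so no trivalent phosphorus is present to reduce the azide in a Staudinger reaction; the E/Z mixture is harmless because both isomers lead to the same C2 in step 3, and no stereocentre is formed.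

**Step 3**
Reactants: 3 2-azido-1,4-dibromo-3-(2-bromo-2-chloroethenyl)benzene
Product: 6 3,4,7-tribromo-2-chloro-1H-indole, via 2,4,7-tribromo-2-chloro-2H-indole 4 (not isolated), via 3,4,7-tribromo-2-chloro-3H-indole 5 (not isolated)
Conditions: Rh2(O2CC3F7)4 (5 mol %), ClCH2CH2Cl, 4 Å MS, 70 °C, dark
Reagents that add atoms: none
Why: Proposed new method: the dirhodium tetrakis(heptafluorobutyrate) (divalent rhodium) should convert the aryl azide into an electrophilic rhodium nitrenoid that closes the pyrrole ring at N1–C2 by a 4π-electron, 5-atom electrocyclization onto the CBrCl terminus (formally 5-endo-trig), giving 2H-indole 4 in which C2 carries both halogens and no hydrogen, so that the benzene ring can only re-aromatize by a 1,2-shift from C2 to the cationic C3. Bromine should be the group that moves, through a bromonium-like bridged transition state or a tight radical pair, because the C–Br bond is weaker and bromine bridges far better than chlorine; chlorine stays on what becomes the C2=N carbon of 3H-indole 5, which tautomerizes to the aromatic 1H-indole 6. The closest known reaction type is the Sundberg indole synthesis from 2-azidostyrenes and its dirhodium-catalysed variants, in which β,β-disubstituted styryl azides give 2,3-disubstituted indoles by selective 1,2-migration of alkyl, aryl, acyl, nitro or sulfonyl groups, together with the [1,5]-halogen shifts of 5-halocyclopentadienes; a halogen as the migrating group in the nitrene cyclization is the new element. No stereocentre remains (C3 of 5 is transient) and both alkene isomers of 3 converge because they give the same C2. The selectivities needed are bromine over chlorine migration and shift over loss of bromine; the first rests on migratory aptitude, the second on a solvent without weak C–H bonds, molecular sieves against hydrolysis of the imidoyl chloride in 5, and exclusion of light.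

**Compound list**
1 | 3,6-dibromo-2-fluorobenzaldehyde | O=Cc1c(F)c(Br)ccc1Br | starting material
2 | 2-azido-3,6-dibromobenzaldehyde | [N-]=[N+]=Nc1c(Br)ccc(Br)c1C=O | intermediate
3 | 2-azido-1,4-dibromo-3-(2-bromo-2-chloroethenyl)benzene, E/Z mixture | [N-]=[N+]=Nc1c(Br)ccc(Br)c1C=C(Br)Cl | intermediate
4 | 2,4,7-tribromo-2-chloro-2H-indole | ClC1(Br)N=C2C(Br)=CC=C(Br)C2=C1 | intermediate (not isolated)
5 | 3,4,7-tribromo-2-chloro-3H-indole, racemic and transient | ClC1=Nc2c(Br)ccc(Br)c2C1Br | intermediate (not isolated)
6 | 3,4,7-tribromo-2-chloro-1H-indole | Clc1[nH]c2c(Br)ccc(Br)c2c1Br | target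

Total step count: 3. Longest linear sequence: 3.

**Steps most likely to fail**

Step 3 (proposed new method). The shift may not be selective or may not occur: chlorine could migrate in competition, bromine could be lost instead of moving, or the doubly flanked azide could decompose by intermolecular nitrene chemistry before it cyclises. The fallback keeps the N1–C2 closure but changes the precursor so that only hydrogen has to move, which is the classical Sundberg reaction. It sets out from 2. Ohira–Bestmann homologation (dimethyl (1-diazo-2-oxopropyl)phosphonate, K2CO3, MeOH) would give 2-azido-1,4-dibromo-3-ethynylbenzene F1. N-Chlorosuccinimide with catalytic AgOAc in acetone would give the chloroalkyne 2-azido-1,4-dibromo-3-(chloroethynyl)benzene F2. Hydrobromination catalysed by Pd(OAc)2 (divalent palladium; LiBr, AcOH, MeCN) would place bromine on the aryl-bearing carbon and give 2-azido-1,4-dibromo-3-[(Z)-1-bromo-2-chloroethenyl]benzene F3. Thermolysis of F3 in chlorobenzene at 120 °C would close N1 onto the CHCl carbon, and a hydrogen shift would then give the indole with Cl at C2 and Br at C3, so the fallback comes back to the route at 6.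

Step 2. The ylide sequence may scramble halogens by halophilic attack and give mixed dihaloalkenes, the ylide or the amide base may add to the azide, and the aldehyde, with both ortho positions occupied, may react slowly. The fallback replaces the Wittig reaction by addition and elimination with no phosphorus at all. It sets out from 2. Bromochloromethyllithium, generated and trapped in situ (CH2BrCl, LiN(i-Pr)2, THF, −78 °C), would add to the aldehyde to give 1-(2-azido-3,6-dibromophenyl)-2-bromo-2-chloroethan-1-ol F4. Mesylation (MsCl, Et3N, CH2Cl2, 0 °C) would give 1-(2-azido-3,6-dibromophenyl)-2-bromo-2-chloroethyl methanesulfonate F5. Elimination with DBU, removing the acidic CHBrCl hydrogen and the benzylic sulfonate, would come back to the route at 3.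

Step 1. Substitution at a carbon flanked on both sides may be slow, and at the temperature then needed the azide ion could also attack the formyl-activated C6 bromide, or the azido aldehyde could lose nitrogen. The fallback brings nitrogen in as an amine, which tolerates forcing conditions, and builds the azide afterwards in the cold. It sets out from 1. Ammonia (7 M in MeOH, DMSO, sealed tube, 70 °C, then dilute aqueous acid to hydrolyse any aldimine) would give 2-amino-3,6-dibromobenzaldehyde F6. Diazotisation and azide transfer (t-BuONO, Me3SiN3, MeCN, 0 °C) would come back to the route at 2.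

**Further compounds**
F1 | step 3 | 2-azido-1,4-dibromo-3-ethynylbenzene | C#Cc1c(Br)ccc(Br)c1N=[N+]=[N-]
F2 | step 3 | 2-azido-1,4-dibromo-3-(chloroethynyl)benzene | ClC#Cc1c(Br)ccc(Br)c1N=[N+]=[N-]
F3 | step 3 | 2-azido-1,4-dibromo-3-[(Z)-1-bromo-2-chloroethenyl]benzene | Cl/C=C(\Br)c1c(Br)ccc(Br)c1N=[N+]=[N-]
F4 | step 2 | 1-(2-azido-3,6-dibromophenyl)-2-bromo-2-chloroethan-1-ol, mixture of racemic diastereomers | OC(C(Br)Cl)c1c(Br)ccc(Br)c1N=[N+]=[N-]
F5 | step 2 | 1-(2-azido-3,6-dibromophenyl)-2-bromo-2-chloroethyl methanesulfonate, mixture of racemic diastereomers | CS(=O)(=O)OC(C(Br)Cl)c1c(Br)ccc(Br)c1N=[N+]=[N-]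
F6 | step 1 | 2-amino-3,6-dibromobenzaldehyde | Nc1c(Br)ccc(Br)c1C=O
A1 | direct plan | 2,5-dibromoaniline | Nc1cc(Br)ccc1Br
A2 | direct plan | ethyl 2-(methylsulfanyl)acetate | CCOC(=O)CSC
A3 | direct plan | 4,7-dibromo-3-(methylsulfanyl)indolin-2-one, racemic | CSC1C(=O)Nc2c(Br)ccc(Br)c21
A4 | direct plan | 4,7-dibromoindolin-2-one | O=C1Cc2c(Br)ccc(Br)c2N1
A5 | direct plan | 4,7-dibromo-2-chloro-1H-indole | Clc1cc2c(Br)ccc(Br)c2[nH]1
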